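**Plan**
1. The retrosynthesis first removes the five benzyl ethers and the 3-O-methyl group, then the C3–O bond, leading back to a flavone with C3–H.
2. Ring C is then cut at C4a–C4, C4–C3 and O1–C2. C4 is a lone carbonyl carbon between ring A carbon C4a and the C3–C2 pair that carries ring B, and O1 sits on C8a next to C4a, so ring C maps onto an ortho-iodophenol (C8a–OH, C4a–I), carbon monoxide (C4) and an arylacetylene (C3≡C2–ring B).
3. Forward, ring A enters as iodophenol 8, made in five steps from 5-bromo-o-vanillin with the formyl group serving as a masked O1. Ring B enters as alkyne 11, made in two steps from 3,4,5-trihydroxybenzaldehyde.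
4. Ring C is the only ring built, in the three-component carbonylative annulation. C3 hydroxylation, O-methylation and global hydrogenolysis finish the route.
5. Stereochemistry: the target has no stereocenter and no stereogenic double bond, so nothing has to be set.

Key step: step 8

Remark: numbered from its hydroxyl-bearing carbon, the iodophenol that maps onto ring A is 3,6-bis(benzyloxy)-2-iodo-5-methoxyphenol (methoxy meta to OH, on the carbon that becomes C7); the free target is an air-sensitive hydroquinone/pyrogallol and is assumed to be handled under argon.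

**Route**

Step 1
Reactants: 1 5-bromo-2-hydroxy-3-methoxybenzaldehyde
Product: 2 2-(benzyloxy)-5-bromo-3-methoxybenzaldehyde
Conditions: BnBr, K2CO3, DMF, 60 °C
Reagents that add atoms: benzyl bromide, BrCc1ccccc1
Why: Williamson etherification of the acidic salicylaldehyde-type phenol is routine and caps the hydroxyl that would otherwise trigger Dakin cleavage of the aldehyde under the peroxide conditions of step 2.

Step 2
Reactants: 2 2-(benzyloxy)-5-bromo-3-methoxybenzaldehyde
Product: 4 2-(benzyloxy)-5-hydroxy-3-methoxybenzaldehyde, via pinacol boronate 3 (not isolated)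
Conditions: B2pin2, PdCl2(dppf) (cat.), KOAc, dioxane, 90 °C; then NaBO3·4H2O, THF/H2O, rt
Reagents that add atoms: sodium perborate tetrahydrate, B(=O)O[O-].[Na+].O.O.O.O
Why: Miyaura borylation of the aryl bromide tolerates the aldehyde, and mild perborate oxidation of the C–B bond (aryl shift from boron to oxygen) should give a phenol that is meta to the formyl group and therefore cannot undergo Dakin cleavage.

Step 3
Reactants: 4 2-(benzyloxy)-5-hydroxy-3-methoxybenzaldehyde
Product: 5 2,5-bis(benzyloxy)-3-methoxybenzaldehyde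
Conditions: BnBr, K2CO3, DMF, 60 °C
Reagents that add atoms: benzyl bromide, BrCc1ccccc1
Why: Williamson etherification of the only acidic site in the molecule.

Step 4
Reactants: 5 2,5-bis(benzyloxy)-3-methoxybenzaldehyde
Product: 6 3,6-bis(benzyloxy)-2-iodo-5-methoxybenzaldehyde
Conditions: NIS (1.05 equiv), TFA, MeCN, 0 °C to rt
Reagents that add atoms: N-iodosuccinimide, O=C1CCC(=O)N1I
Why: Electrophilic aromatic iodination should go to C6 of 5, which is para to the 3-methoxy and ortho to the 5-benzyloxy group, rather than to C4, which is wedged between two alkoxy groups; this is the same bias that sends halogenation of 3,5-dialkoxybenzaldehydes to the position next to the formyl group.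

Step 5
Reactants: 6 3,6-bis(benzyloxy)-2-iodo-5-methoxybenzaldehyde
Product: 8 3,6-bis(benzyloxy)-2-iodo-5-methoxyphenol, via aryl formate 7 (not isolated)
Conditions: mCPBA, CH2Cl2, 0 °C to rt; then K2CO3 (cat.), MeOH, rt
Reagents that add atoms: 3-chloroperbenzoic acid, O=C(OO)c1cccc(Cl)c1
Why: Baeyer–Villiger (Dakin-type) oxidation in which the electron-rich, ortho-benzyloxy-substituted aryl group migrates in preference to hydride, followed by mild methanolysis of the formate; without added strong acid the peracid should leave the aryl iodide alone.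

Step 6
Reactants: 9 3,4,5-trihydroxybenzaldehyde
Product: 10 3,4,5-tris(benzyloxy)benzaldehyde
Conditions: BnBr (3.3 equiv), K2CO3, DMF, 70 °C, under argon
Reagents that add atoms: benzyl bromide, BrCc1ccccc1
Why: Threefold Williamson etherification of the pyrogallol hydroxyls, run under argon so that the free triol is not oxidised by air before it is capped.

Step 7
Reactants: 10 3,4,5-tris(benzyloxy)benzaldehyde
Product: 11 5-ethynyl-1,2,3-tris(benzyloxy)benzene
Conditions: dimethyl (1-diazo-2-oxopropyl)phosphonate, K2CO3, MeOH/THF, 0 °C to rt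
Reagents that add atoms: dimethyl (1-diazo-2-oxopropyl)phosphonate, CC(=O)C(=[N+]=[N-])P(=O)(OC)OC
Why: Ohira–Bestmann (Seyferth–Gilbert) homologation: the diazomethylphosphonate released by methanolysis adds to the non-enolisable aldehyde, and loss of dimethyl phosphate and nitrogen with a 1,2-hydride shift gives the terminal alkyne under conditions that benzyl ethers tolerate.

Step 8
Reactants: 8 3,6-bis(benzyloxy)-2-iodo-5-methoxyphenol, 11 5-ethynyl-1,2,3-tris(benzyloxy)benzene, 12 carbon monoxide
Product: 15 5,8-bis(benzyloxy)-7-methoxy-2-[3,4,5-tris(benzyloxy)phenyl]-4H-chromen-4-one, via hydroxyaryl ynone 13 (not isolated), via enaminone 14 (not isolated)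
Conditions: CO (20 bar), PdCl2(dppf) (5 mol%), Et2NH, 120 °C, autoclave
Reagents that add atoms: none
Why: Zerovalent palladium, formed in the amine from the divalent palladium precatalyst PdCl2(dppf), inserts into the C–I bond of 8, CO inserts to give an aroylpalladium species, and coupling with the acetylide of 11 releases the ortho-hydroxyaryl ynone 13 (C4a–C4 and C4–C3 formed). Diethylamine then adds to the ynone to give enaminone 14, and the phenol oxygen attacks the amine-bearing carbon and expels Et2NH, forming O1–C2. The closest known reaction is the palladium-catalysed carbonylative Sonogashira annulation of ortho-iodophenols with terminal alkynes to flavones in a secondary amine. Ring C closes in a 6-endo mode (6-endo-dig with respect to the ynone, carried out as a 6-endo-trig addition–elimination on the enaminone), and no stereocenter is created. Two selectivities are needed: CO insertion before alkynylation, secured by the CO pressure, the absence of a copper co-catalyst and the two ortho substituents that favour insertion at the crowded arylpalladium centre; and 6-endo over 5-exo closure (aurone), secured by the amine, which turns the distal alkyne carbon into the electrophilic enaminone carbon. Ring A needs no regiocontrol because the oxygens destined for O1, C5, C7 and C8 are already fixed in 8.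

Step 9
Reactants: 15 5,8-bis(benzyloxy)-7-methoxy-2-[3,4,5-tris(benzyloxy)phenyl]-4H-chromen-4-one
Product: 18 5,8-bis(benzyloxy)-3-hydroxy-7-methoxy-2-[3,4,5-tris(benzyloxy)phenyl]-4H-chromen-4-one, via 3-lithioflavone 16 (not isolated), via dimethyl boronate 17 (not isolated)
Conditions: LiN(iPr)2, THF, −78 °C; B(OMe)3, −78 °C to rt; then AcOH, 30% H2O2, 0 °C to rt
Reagents that add atoms: hydrogen peroxide, OO
Why: Deprotonation of the chromone C3–H by the lithium amide is known for flavones, and borate trapping followed by oxidative carbon-to-oxygen migration should give the flavonol, while the amide base at −78 °C is too weak to remove benzylic ether protons.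

Step 10
Reactants: 18 5,8-bis(benzyloxy)-3-hydroxy-7-methoxy-2-[3,4,5-tris(benzyloxy)phenyl]-4H-chromen-4-one
Product: 19 5,8-bis(benzyloxy)-3,7-dimethoxy-2-[3,4,5-tris(benzyloxy)phenyl]-4H-chromen-4-one
Conditions: MeI, K2CO3, DMF, rt
Reagents that add atoms: methyl iodide, CI
Why: Williamson O-methylation of the only free hydroxyl, the acidic 3-OH of the flavonol.

Step 11
Reactants: 19 5,8-bis(benzyloxy)-3,7-dimethoxy-2-[3,4,5-tris(benzyloxy)phenyl]-4H-chromen-4-one
Product: 20 5,8-dihydroxy-3,7-dimethoxy-2-(3,4,5-trihydroxyphenyl)-4H-chromen-4-one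
Conditions: H2 (1 atm), Pd/C (10%), THF/MeOH, rt; filtration and concentration under argon
Reagents that add atoms: none
Why: Catalytic hydrogenolysis should cleave all five benzyl aryl ethers while the methyl ethers and the tetrasubstituted C2–C3 double bond of the chromone stay intact, and the reducing medium protects the hydroquinone and pyrogallol units until isolation.

**Compound list**
1 | 5-bromo-2-hydroxy-3-methoxybenzaldehyde | COc1cc(Br)cc(C=O)c1O | starting material
2 | 2-(benzyloxy)-5-bromo-3-methoxybenzaldehyde | COc1cc(Br)cc(C=O)c1OCc1ccccc1 | intermediate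
3 | 2-(benzyloxy)-3-methoxy-5-(4,4,5,5-tetramethyl-1,3,2-dioxaborolan-2-yl)benzaldehyde | COc1cc(B2OC(C)(C)C(C)(C)O2)cc(C=O)c1OCc1ccccc1 | intermediate
4 | 2-(benzyloxy)-5-hydroxy-3-methoxybenzaldehyde | COc1cc(O)cc(C=O)c1OCc1ccccc1 | intermediate
5 | 2,5-bis(benzyloxy)-3-methoxybenzaldehyde | COc1cc(OCc2ccccc2)cc(C=O)c1OCc1ccccc1 | intermediate
6 | 3,6-bis(benzyloxy)-2-iodo-5-methoxybenzaldehyde | COc1cc(OCc2ccccc2)c(I)c(C=O)c1OCc1ccccc1 | intermediate
7 | 3,6-bis(benzyloxy)-2-iodo-5-methoxyphenyl formate | COc1cc(OCc2ccccc2)c(I)c(OC=O)c1OCc1ccccc1 | intermediate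
8 | 3,6-bis(benzyloxy)-2-iodo-5-methoxyphenol | COc1cc(OCc2ccccc2)c(I)c(O)c1OCc1ccccc1 | intermediate
9 | 3,4,5-trihydroxybenzaldehyde | O=Cc1cc(O)c(O)c(O)c1 | starting material
10 | 3,4,5-tris(benzyloxy)benzaldehyde | O=Cc1cc(OCc2ccccc2)c(OCc2ccccc2)c(OCc2ccccc2)c1 | intermediate
11 | 5-ethynyl-1,2,3-tris(benzyloxy)benzene | C#Cc1cc(OCc2ccccc2)c(OCc2ccccc2)c(OCc2ccccc2)c1 | intermediate
12 | carbon monoxide | [C-]#[O+] | starting material
13 | 1-[3,6-bis(benzyloxy)-2-hydroxy-4-methoxyphenyl]-3-[3,4,5-tris(benzyloxy)phenyl]prop-2-yn-1-one | COc1cc(OCc2ccccc2)c(C(=O)C#Cc2cc(OCc3ccccc3)c(OCc3ccccc3)c(OCc3ccccc3)c2)c(O)c1OCc1ccccc1 | intermediate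
14 | (E)-1-[3,6-bis(benzyloxy)-2-hydroxy-4-methoxyphenyl]-3-(diethylamino)-3-[3,4,5-tris(benzyloxy)phenyl]prop-2-en-1-one | COc1cc(OCc2ccccc2)c(C(=O)/C=C(/N(CC)CC)c2cc(OCc3ccccc3)c(OCc3ccccc3)c(OCc3ccccc3)c2)c(O)c1OCc1ccccc1 | intermediate
15 | 5,8-bis(benzyloxy)-7-methoxy-2-[3,4,5-tris(benzyloxy)phenyl]-4H-chromen-4-one | COc1cc(OCc2ccccc2)c2c(=O)cc(-c3cc(OCc4ccccc4)c(OCc4ccccc4)c(OCc4ccccc4)c3)oc2c1OCc1ccccc1 | intermediate
16 | {5,8-bis(benzyloxy)-7-methoxy-4-oxo-2-[3,4,5-tris(benzyloxy)phenyl]-4H-chromen-3-yl}lithium | COc1cc(OCc2ccccc2)c2c(=O)c([Li])c(-c3cc(OCc4ccccc4)c(OCc4ccccc4)c(OCc4ccccc4)c3)oc2c1OCc1ccccc1 | intermediate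
17 | dimethyl {5,8-bis(benzyloxy)-7-methoxy-4-oxo-2-[3,4,5-tris(benzyloxy)phenyl]-4H-chromen-3-yl}boronate | COc1cc(OCc2ccccc2)c2c(=O)c(B(OC)OC)c(-c3cc(OCc4ccccc4)c(OCc4ccccc4)c(OCc4ccccc4)c3)oc2c1OCc1ccccc1 | intermediate
18 | 5,8-bis(benzyloxy)-3-hydroxy-7-methoxy-2-[3,4,5-tris(benzyloxy)phenyl]-4H-chromen-4-one | COc1cc(OCc2ccccc2)c2c(=O)c(O)c(-c3cc(OCc4ccccc4)c(OCc4ccccc4)c(OCc4ccccc4)c3)oc2c1OCc1ccccc1 | intermediate
19 | 5,8-bis(benzyloxy)-3,7-dimethoxy-2-[3,4,5-tris(benzyloxy)phenyl]-4H-chromen-4-one | COc1cc(OCc2ccccc2)c2c(=O)c(OC)c(-c3cc(OCc4ccccc4)c(OCc4ccccc4)c(OCc4ccccc4)c3)oc2c1OCc1ccccc1 | intermediate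
20 | 5,8-dihydroxy-3,7-dimethoxy-2-(3,4,5-trihydroxyphenyl)-4H-chromen-4-one (5,8,3',4',5'-pentahydroxy-3,7-dimethoxyflavone) | COc1cc(O)c2c(=O)c(OC)c(-c3cc(O)c(O)c(O)c3)oc2c1O | target

**Step count**
Total: 11 steps. Longest linear sequence: 9 steps (steps 1–5 and 8–11, from compound 1).

**Steps most likely to fail**

Step 4. Iodination may go to the wrong ring position (C4, between the two alkoxy groups) or occur twice. The fallback places the iodine by directed ortho-metalation after the aldehyde has been turned into the phenol; it sets out from 5 and returns at 8, replacing steps 4 and 5 and keeping the peracid away from the aryl iodide. Baeyer–Villiger oxidation of 5 (mCPBA, CH2Cl2) would give 2,5-bis(benzyloxy)-3-methoxyphenyl formate F1, and methanolysis (K2CO3, MeOH) would give 2,5-bis(benzyloxy)-3-methoxyphenol F2. Carbamoylation (ClCONEt2, K2CO3, MeCN, reflux) would give 2,5-bis(benzyloxy)-3-methoxyphenyl diethylcarbamate F3. Treatment with s-BuLi/TMEDA in THF at −78 °C should lithiate the position flanked by the carbamate and the 5-benzyloxy group, the carbamate being the strongest director on the ring, to give [3,6-bis(benzyloxy)-2-(diethylcarbamoyloxy)-4-methoxyphenyl]lithium F4. Quenching with I2 would give 3,6-bis(benzyloxy)-2-iodo-5-methoxyphenyl diethylcarbamate F5, and hydrolysis of the carbamate (NaOH, EtOH, reflux) would return to iodophenol 8.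

Step 8. Oxidative addition into the hindered, electron-rich C–I bond may stall, direct alkynylation may outrun CO insertion (leading on to benzofuran formation), or five-membered closure may compete. The fallback forms the same three bonds of ring C but brings the C4 carbonyl in on the alkyne instead of from CO gas; it sets out from 8 and 11 and returns at 15. Protection of 8 (MOMCl, iPr2NEt, CH2Cl2) would give 1,4-bis(benzyloxy)-2-iodo-5-methoxy-3-(methoxymethoxy)benzene F6. Deprotonation of 11 with n-BuLi (THF, −78 °C) would give {[3,4,5-tris(benzyloxy)phenyl]ethynyl}lithium F7, which with N-methoxy-N-methylcarbamoyl chloride would give N-methoxy-N-methyl-3-[3,4,5-tris(benzyloxy)phenyl]prop-2-ynamide F8. Iodine–magnesium exchange of F6 with iPrMgCl·LiCl (THF, −20 °C) would give [3,6-bis(benzyloxy)-4-methoxy-2-(methoxymethoxy)phenyl]magnesium chloride F9, and its addition to F8 would give 1-[3,6-bis(benzyloxy)-4-methoxy-2-(methoxymethoxy)phenyl]-3-[3,4,5-tris(benzyloxy)phenyl]prop-2-yn-1-one F10. HCl in MeOH would remove the methoxymethyl group to give ynone 13, and Et2NH in EtOH would close ring C through enaminone 14 to flavone 15.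

Step 9. Addition of the amide base to the chromone, or base-induced opening of ring C, may compete with removal of H3. The fallback oxygenates C3 by epoxidation; it sets out from 15 and returns at 18. Dimethyldioxirane in acetone/CH2Cl2 at 0 °C should give the racemic, cis-fused 2,3-epoxide 3,6-bis(benzyloxy)-4-methoxy-1a-[3,4,5-tris(benzyloxy)phenyl]-1a,7a-dihydro-7H-oxireno[2,3-b]chromen-7-one F11. Catalytic p-TsOH in CH2Cl2 would then open the oxirane at C2 and, after loss of H3, give flavonol 18.

**Further compounds**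
F1 | step 4 | 2,5-bis(benzyloxy)-3-methoxyphenyl formate | COc1cc(OCc2ccccc2)cc(OC=O)c1OCc1ccccc1
F2 | step 4 | 2,5-bis(benzyloxy)-3-methoxyphenol | COc1cc(OCc2ccccc2)cc(O)c1OCc1ccccc1
F3 | step 4 | 2,5-bis(benzyloxy)-3-methoxyphenyl diethylcarbamate | CCN(CC)C(=O)Oc1cc(OCc2ccccc2)cc(OC)c1OCc1ccccc1
F4 | step 4 | [3,6-bis(benzyloxy)-2-(diethylcarbamoyloxy)-4-methoxyphenyl]lithium | [Li]c1c(OCc2ccccc2)cc(OC)c(OCc2ccccc2)c1OC(=O)N(CC)CC
F5 | step 4 | 3,6-bis(benzyloxy)-2-iodo-5-methoxyphenyl diethylcarbamate | CCN(CC)C(=O)Oc1c(I)c(OCc2ccccc2)cc(OC)c1OCc1ccccc1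
F6 | step 8 | 1,4-bis(benzyloxy)-2-iodo-5-methoxy-3-(methoxymethoxy)benzene | COCOc1c(I)c(OCc2ccccc2)cc(OC)c1OCc1ccccc1
F7 | step 8 | {[3,4,5-tris(benzyloxy)phenyl]ethynyl}lithium | [Li]C#Cc1cc(OCc2ccccc2)c(OCc2ccccc2)c(OCc2ccccc2)c1
F8 | step 8 | N-methoxy-N-methyl-3-[3,4,5-tris(benzyloxy)phenyl]prop-2-ynamide | CON(C)C(=O)C#Cc1cc(OCc2ccccc2)c(OCc2ccccc2)c(OCc2ccccc2)c1
F9 | step 8 | [3,6-bis(benzyloxy)-4-methoxy-2-(methoxymethoxy)phenyl]magnesium chloride | COCOc1c([Mg]Cl)c(OCc2ccccc2)cc(OC)c1OCc1ccccc1
F10 | step 8 | 1-[3,6-bis(benzyloxy)-4-methoxy-2-(methoxymethoxy)phenyl]-3-[3,4,5-tris(benzyloxy)phenyl]prop-2-yn-1-one | COCOc1c(C(=O)C#Cc2cc(OCc3ccccc3)c(OCc3ccccc3)c(OCc3ccccc3)c2)c(OCc2ccccc2)cc(OC)c1OCc1ccccc1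
F11 | step 9 | 3,6-bis(benzyloxy)-4-methoxy-1a-[3,4,5-tris(benzyloxy)phenyl]-1a,7a-dihydro-7H-oxireno[2,3-b]chromen-7-one (racemic, cis-fused; one enantiomer drawn) | O=C1[C@@H]2O[C@]2(c2cc(OCc3ccccc3)c(OCc3ccccc3)c(OCc3ccccc3)c2)Oc2c1c(OCc1ccccc1)cc(OC)c2OCc1ccccc1
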